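The route rests on cutting the 2-alkylidene-hexahydrofuro[3,2-b]pyran at its C3–C3a bond and its O1–C2 bond. The enol-ether carbon C2 is a masked ketone placed 1,5 to the pyran oxygen O4 and 1,4 to the furan oxygen O1. In one flask, olefin cross-metathesis joins a crotonoyl β-keto-γ-butyrolactone to acyclic (3S,6R)-hept-1-ene-3,6-diol (C3–C3a, as an enone), the remote hydroxyl closes the pyran by oxa-Michael addition and sets C3a, and the former allylic hydroxyl ketalises and dehydrates onto C2 (O1–C2). The precursor therefore holds neither oxygen heterocycle. The lactone comes from an intramolecular Michael addition, and a late macrolactonisation closes the ten-membered ring.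

Key step: step 11

Remark: β-keto lactones 14 and 17–19 are carried as mixtures of C4 epimers and enol tautomers; this centre and the hemiketal carbon of 19 are left unspecified in the SMILES, because both become trigonal in step 11.

Step 1
Reactants: 1 (R)-γ-valerolactone [(5R)-5-methyloxolan-2-one]
Product: 2 (4R)-4-hydroxy-N-methoxy-N-methylpentanamide
Conditions: MeNH(OMe)·HCl, AlMe3, CH2Cl2, 0 °C to rt; cold dilute HCl work-up; used crude
Reagents that add atoms: N,O-dimethylhydroxylamine hydrochloride, CNOC.Cl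
Why: Weinreb aminolysis of a lactone by the aluminium amide made in situ opens the ring at the acyl carbon and leaves the (R)-carbinol centre untouched.

Step 2
Reactants: 2 (4R)-4-hydroxy-N-methoxy-N-methylpentanamide
Product: 3 (4R)-4-[(tert-butyldimethylsilyl)oxy]-N-methoxy-N-methylpentanamide
Conditions: TBSCl, imidazole, DMF, rt
Reagents that add atoms: tert-butyldimethylsilyl chloride, CC(C)(C)[Si](C)(C)Cl
Why: Imidazole-mediated silylation of the secondary alcohol stops relactonisation and masks the hydroxyl until step 12.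

Step 3
Reactants: 3 (4R)-4-[(tert-butyldimethylsilyl)oxy]-N-methoxy-N-methylpentanamide
Product: 4 (6R)-6-[(tert-butyldimethylsilyl)oxy]hept-1-en-3-one
Conditions: CH2=CHMgBr, THF, 0 °C; inverse quench into cold 1 M HCl
Reagents that add atoms: vinylmagnesium bromide, C=C[Mg]Br
Why: Weinreb ketone synthesis, in which the chelated tetrahedral magnesium intermediate survives until the acidic inverse quench, so the vinyl ketone is released without over-addition or aza-Michael addition of the liberated amine.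

Step 4
Reactants: 5 tert-butyl acetate; 6 acrolein
Product: 7 tert-butyl (±)-3-hydroxypent-4-enoate
Conditions: LiN(iPr)2, THF, −78 °C; then 6, −78 °C; aq. NH4Cl
Reagents that add atoms: none
Why: Aldol addition of the lithium ester enolate to the aldehyde of acrolein (1,2-addition at low temperature) gives the racemic allylic alcohol.

Step 5
Reactants: 7 tert-butyl (±)-3-hydroxypent-4-enoate
Product: 8 tert-butyl (3S)-3-hydroxypent-4-enoate
Conditions: Ti(OiPr)4 (10 mol %), D-(−)-diisopropyl tartrate (15 mol %), tBuOOH (0.6 equiv), 4 Å molecular sieves, CH2Cl2, −20 °C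
Reagents that add atoms: none
Why: Sharpless kinetic resolution of a secondary allylic alcohol, in which the D-(−)-tartrate catalyst should epoxidise the (R)-enantiomer much faster, so the (S)-alcohol is recovered and its centre is set by catalyst control.

Step 6
Reactants: 8 tert-butyl (3S)-3-hydroxypent-4-enoate; 4 (6R)-6-[(tert-butyldimethylsilyl)oxy]hept-1-en-3-one
Product: 9 tert-butyl (3S,4E,9R)-9-[(tert-butyldimethylsilyl)oxy]-3-hydroxy-6-oxodec-4-enoate
Conditions: second-generation Hoveyda–Grubbs catalyst (C31H38Cl2N2ORu, 5 mol %), 4 (1.5 equiv), CH2Cl2, 40 °C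
Reagents that add atoms: none
Why: Olefin cross-metathesis between an allylic alcohol and a vinyl ketone, driven by loss of ethene, should give the thermodynamically favoured E-enone without touching either stereocentre.

Step 7
Reactants: 10 Meldrum's acid (2,2-dimethyl-1,3-dioxane-4,6-dione); 11 (E)-but-2-enoyl chloride
Product: 12 5-[(2E)-1-hydroxybut-2-en-1-ylidene]-2,2-dimethyl-1,3-dioxane-4,6-dione
Conditions: pyridine, CH2Cl2, 0 °C to rt
Reagents that add atoms: none
Why: C-acylation of Meldrum's acid by an acid chloride (Oikawa–Yonemitsu protocol) gives the enolised acyl derivative, a storable acylketene precursor.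

Step 8
Reactants: 9 tert-butyl (3S,4E,9R)-9-[(tert-butyldimethylsilyl)oxy]-3-hydroxy-6-oxodec-4-enoate; 12 5-[(2E)-1-hydroxybut-2-en-1-ylidene]-2,2-dimethyl-1,3-dioxane-4,6-dione
Product: 14 tert-butyl 2-[(2S,3R)-4-[(2E)-but-2-enoyl]-3-{(5R)-5-[(tert-butyldimethylsilyl)oxy]-2-oxohexyl}-5-oxooxolan-2-yl]acetate, via keto ester 13 (not isolated)
Conditions: 12 (1.1 equiv), toluene, 80 °C; then DBU (0.5 equiv), 0 °C to rt
Reagents that add atoms: none
Why: Thermolysis of the acyl Meldrum's acid releases an acylketene that the secondary alcohol traps to give 13, and base then triggers a 5-exo-trig intramolecular Michael addition of the β-keto ester onto the γ-acyloxy enone; ring carbon C3 should be set trans to the C2 side chain because the allylic C–H eclipses the alkene in the transition state (minimised allylic strain).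

Step 9
Reactants: 4 (6R)-6-[(tert-butyldimethylsilyl)oxy]hept-1-en-3-one
Product: 15 (3S,6R)-6-[(tert-butyldimethylsilyl)oxy]hept-1-en-3-ol
Conditions: (R)-2-methyl-CBS-oxazaborolidine (C18H20BNO, 20 mol %), catecholborane, toluene, −78 °C; aq. NaOH work-up
Reagents that add atoms: none
Why: Corey–Bakshi–Shibata reduction, in which the vinyl group acts as the large substituent so that the (R)-oxazaborolidine should give the (3S)-carbinol, while catecholborane at low temperature avoids hydroboration of the alkene.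

Step 10
Reactants: 15 (3S,6R)-6-[(tert-butyldimethylsilyl)oxy]hept-1-en-3-ol
Product: 16 (3S,6R)-hept-1-ene-3,6-diol
Conditions: TsOH·H2O (10 mol %), MeOH, rt
Reagents that add atoms: none
Why: Acid-catalysed methanolysis of the silyl ether frees the C6 hydroxyl needed for pyran formation under conditions too mild to ionise the allylic carbinol.

Step 11
Reactants: 14 tert-butyl 2-[(2S,3R)-4-[(2E)-but-2-enoyl]-3-{(5R)-5-[(tert-butyldimethylsilyl)oxy]-2-oxohexyl}-5-oxooxolan-2-yl]acetate; 16 (3S,6R)-hept-1-ene-3,6-diol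
Product: 20 tert-butyl 2-[(2S,3R,4E)-3-{(5R)-5-[(tert-butyldimethylsilyl)oxy]-2-oxohexyl}-4-[(3aS,5R,7aS)-5-methylhexahydro-2H-furo[3,2-b]pyran-2-ylidene]-5-oxooxolan-2-yl]acetate, via enone 17 (not isolated), via oxane ketone 18 (not isolated), via hemiketal 19 (not isolated)
Conditions: second-generation Hoveyda–Grubbs catalyst (C31H38Cl2N2ORu, 10 mol %), 16 (2 equiv), CH2Cl2, 40 °C; then CSA (0.3 equiv), 40 °C
Reagents that add atoms: none
Why: The ruthenium carbene exchanges the propenyl terminus of 14 for the vinyl carbinol of 16 (propene lost) to give E-enone 17 and with it the C3–C3a bond; under acid the C6 hydroxyl of the former diol adds 6-exo-trig to the enone (oxa-Michael) to close the pyran, and the former allylic hydroxyl adds 5-exo-trig to the ketone to give hemiketal 19, whose E1 dehydration towards the lactone α-carbon forms the O1–C2 enol ether. The closest known reaction types are the tandem olefin cross-metathesis/oxa-conjugate cyclisation to 2,6-cis-tetrahydropyrans and the acid-mediated cyclodehydration of ε-hydroxy-β-keto esters to 2-alkylidenetetrahydrofurans. The new stereocentre C3a should be set under thermodynamic control: the oxa-Michael addition is reversible under CSA, the 2,6-cis-oxane with equatorial acylmethyl and methyl groups is favoured, and only this epimer holds the axial hydroxyl cis to the side chain, so it alone is drained into the strain-free cis-fused bicycle. The E geometry of the tetrasubstituted push–pull alkene (ring oxygen anti to the lactone carbonyl) is likewise the thermodynamic one and can equilibrate through the oxocarbenium ion. The step needs cross- over homo-metathesis, secured by excess 16 and by the crotonoyl group being the only alkene in 14, and dehydration into conjugation and not into the ring, secured by the acidity of the lactone α-hydrogen.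

Step 12
Reactants: 20 tert-butyl 2-[(2S,3R,4E)-3-{(5R)-5-[(tert-butyldimethylsilyl)oxy]-2-oxohexyl}-4-[(3aS,5R,7aS)-5-methylhexahydro-2H-furo[3,2-b]pyran-2-ylidene]-5-oxooxolan-2-yl]acetate
Product: 21 2-[(2S,3R,4E)-3-[(5R)-5-hydroxy-2-oxohexyl]-4-[(3aS,5R,7aS)-5-methylhexahydro-2H-furo[3,2-b]pyran-2-ylidene]-5-oxooxolan-2-yl]acetic acid
Conditions: TFA/CH2Cl2/H2O (10:10:1), 0 °C to rt
Reagents that add atoms: none
Why: Acidolysis removes the tert-butyl ester (as isobutene) and the silyl ether in one operation, and the push–pull enol ether, deactivated toward C-protonation by the lactone carbonyl, should survive.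

Step 13
Reactants: 21 2-[(2S,3R,4E)-3-[(5R)-5-hydroxy-2-oxohexyl]-4-[(3aS,5R,7aS)-5-methylhexahydro-2H-furo[3,2-b]pyran-2-ylidene]-5-oxooxolan-2-yl]acetic acid
Product: 23 Cordycicadin D, via mixed anhydride 22 (not isolated)
Conditions: 2-methyl-6-nitrobenzoic anhydride (1.3 equiv), DMAP (3 equiv), CH2Cl2 (1 mM, slow addition of 21), rt
Reagents that add atoms: none
Why: Shiina macrolactonisation, in which the mixed anhydride formed in situ is opened by DMAP and the acylpyridinium is captured by the side-chain hydroxyl under high dilution, closing the ten-membered lactone with retention at the carbinol centre.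

Compound list
1 | (R)-γ-valerolactone, (5R)-5-methyloxolan-2-one | C[C@@H]1CCC(=O)O1 | starting material
2 | (4R)-4-hydroxy-N-methoxy-N-methylpentanamide | C[C@@H](O)CCC(=O)N(C)OC | intermediate
3 | (4R)-4-[(tert-butyldimethylsilyl)oxy]-N-methoxy-N-methylpentanamide | C[C@@H](O[Si](C)(C)C(C)(C)C)CCC(=O)N(C)OC | intermediate
4 | (6R)-6-[(tert-butyldimethylsilyl)oxy]hept-1-en-3-one | C[C@@H](O[Si](C)(C)C(C)(C)C)CCC(=O)C=C | intermediate
5 | tert-butyl acetate | CC(=O)OC(C)(C)C | starting material
6 | acrolein (prop-2-enal) | C=CC=O | starting material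
7 | tert-butyl (±)-3-hydroxypent-4-enoate | C=CC(O)CC(=O)OC(C)(C)C | intermediate
8 | tert-butyl (3S)-3-hydroxypent-4-enoate | C=C[C@@H](O)CC(=O)OC(C)(C)C | intermediate
9 | tert-butyl (3S,4E,9R)-9-[(tert-butyldimethylsilyl)oxy]-3-hydroxy-6-oxodec-4-enoate | C[C@@H](O[Si](C)(C)C(C)(C)C)CCC(=O)/C=C/[C@@H](O)CC(=O)OC(C)(C)C | intermediate
10 | Meldrum's acid (2,2-dimethyl-1,3-dioxane-4,6-dione) | CC1(C)OC(=O)CC(=O)O1 | starting material
11 | (E)-but-2-enoyl chloride | C/C=C/C(=O)Cl | starting material
12 | 5-[(2E)-1-hydroxybut-2-en-1-ylidene]-2,2-dimethyl-1,3-dioxane-4,6-dione | C/C=C/C(O)=C1C(=O)OC(C)(C)OC1=O | intermediate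
13 | tert-butyl (3S,4E,9R)-9-[(tert-butyldimethylsilyl)oxy]-6-oxo-3-{[(4E)-3-oxohex-4-enoyl]oxy}dec-4-enoate | C[C@@H](O[Si](C)(C)C(C)(C)C)CCC(=O)/C=C/[C@@H](OC(=O)CC(=O)/C=C/C)CC(=O)OC(C)(C)C | intermediate (not isolated)
14 | tert-butyl 2-[(2S,3R)-4-[(2E)-but-2-enoyl]-3-{(5R)-5-[(tert-butyldimethylsilyl)oxy]-2-oxohexyl}-5-oxooxolan-2-yl]acetate | C[C@@H](O[Si](C)(C)C(C)(C)C)CCC(=O)C[C@@H]1C(C(=O)/C=C/C)C(=O)O[C@H]1CC(=O)OC(C)(C)C | intermediate
15 | (3S,6R)-6-[(tert-butyldimethylsilyl)oxy]hept-1-en-3-ol | C[C@@H](O[Si](C)(C)C(C)(C)C)CC[C@H](O)C=C | intermediate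
16 | (3S,6R)-hept-1-ene-3,6-diol | C[C@@H](O)CC[C@H](O)C=C | intermediate
17 | tert-butyl 2-[(2S,3R)-3-{(5R)-5-[(tert-butyldimethylsilyl)oxy]-2-oxohexyl}-4-[(2E,4S,7R)-4,7-dihydroxyoct-2-enoyl]-5-oxooxolan-2-yl]acetate | C[C@@H](O[Si](C)(C)C(C)(C)C)CCC(=O)C[C@@H]1C(C(=O)/C=C/[C@@H](O)CC[C@@H](C)O)C(=O)O[C@H]1CC(=O)OC(C)(C)C | intermediate (not isolated)
18 | tert-butyl 2-[(2S,3R)-3-{(5R)-5-[(tert-butyldimethylsilyl)oxy]-2-oxohexyl}-4-{2-[(2S,3S,6R)-3-hydroxy-6-methyloxan-2-yl]acetyl}-5-oxooxolan-2-yl]acetate | C[C@@H](O[Si](C)(C)C(C)(C)C)CCC(=O)C[C@@H]1C(C(=O)C[C@@H]2O[C@H](C)CC[C@@H]2O)C(=O)O[C@H]1CC(=O)OC(C)(C)C | intermediate (not isolated)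
19 | tert-butyl 2-[(2S,3R)-3-{(5R)-5-[(tert-butyldimethylsilyl)oxy]-2-oxohexyl}-4-[(3aS,5R,7aS)-2-hydroxy-5-methylhexahydro-2H-furo[3,2-b]pyran-2-yl]-5-oxooxolan-2-yl]acetate | C[C@@H](O[Si](C)(C)C(C)(C)C)CCC(=O)C[C@@H]1C(C2(O)C[C@@H]3O[C@H](C)CC[C@@H]3O2)C(=O)O[C@H]1CC(=O)OC(C)(C)C | intermediate (not isolated)
20 | tert-butyl 2-[(2S,3R,4E)-3-{(5R)-5-[(tert-butyldimethylsilyl)oxy]-2-oxohexyl}-4-[(3aS,5R,7aS)-5-methylhexahydro-2H-furo[3,2-b]pyran-2-ylidene]-5-oxooxolan-2-yl]acetate | C[C@@H](O[Si](C)(C)C(C)(C)C)CCC(=O)C[C@@H]1/C(=C2/C[C@@H]3O[C@H](C)CC[C@@H]3O2)C(=O)O[C@H]1CC(=O)OC(C)(C)C | intermediate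
21 | 2-[(2S,3R,4E)-3-[(5R)-5-hydroxy-2-oxohexyl]-4-[(3aS,5R,7aS)-5-methylhexahydro-2H-furo[3,2-b]pyran-2-ylidene]-5-oxooxolan-2-yl]acetic acid | C[C@@H](O)CCC(=O)C[C@@H]1/C(=C2/C[C@@H]3O[C@H](C)CC[C@@H]3O2)C(=O)O[C@H]1CC(=O)O | intermediate
22 | mixed anhydride of 21 with 2-methyl-6-nitrobenzoic acid | C[C@@H](O)CCC(=O)C[C@@H]1/C(=C2/C[C@@H]3O[C@H](C)CC[C@@H]3O2)C(=O)O[C@H]1CC(=O)OC(=O)c1c(C)cccc1[N+](=O)[O-] | intermediate (not isolated)
23 | Cordycicadin D | C[C@@H]1CCC(=O)C[C@@H]2/C(=C3/C[C@@H]4O[C@H](C)CC[C@@H]4O3)C(=O)O[C@H]2CC(=O)O1 | target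

Total step count: 13
Longest linear sequence: 8 steps (steps 1, 2, 3, 6, 8, 11, 12, 13)

Steps most likely to fail

Step 11. The cross-metathesis may stall because the largely enolised 1,3-dicarbonyl can chelate ruthenium and the internal crotonoyl alkene turns over slowly, so homodimerisation and double-bond migration of 16 take over. In the acid phase an aldol condensation between the two ketones could also compete with ketalisation. The fallback sets out from 9 and 16 and comes back to the route at 20; it reaches the same enone 17 by carbonyl olefination instead of metathesis and keeps the one-flask cascade. Ozonolysis of 16 (O3, CH2Cl2/MeOH, −78 °C; Me2S) gives the lactol (3S,6R)-6-methyloxane-2,3-diol F1. Alcohol 9 is heated with tert-butyl 4-chloro-3-oxobutanoate (toluene, 110 °C) to give tert-butyl (3S,4E,9R)-9-[(tert-butyldimethylsilyl)oxy]-3-[(4-chloro-3-oxobutanoyl)oxy]-6-oxodec-4-enoate F2. This closes by a neutral Michael addition (FeCl3·6H2O, 5 mol %, CH2Cl2, rt) to tert-butyl 2-[(2S,3R)-3-{(5R)-5-[(tert-butyldimethylsilyl)oxy]-2-oxohexyl}-4-(2-chloroacetyl)-5-oxooxolan-2-yl]acetate F3. PPh3 (THF, rt) converts it into the acylmethyl triphenylphosphonium chloride F4, and aqueous Na2CO3 gives the keto-stabilised ylide, the 4-[(triphenylphosphoranylidene)acetyl] lactone F5. Wittig reaction of F5 with the open-chain aldehyde form of F1 (toluene, 60 °C, PhCO2H cat.), followed by CSA in the same flask, passes through 17, 18 and 19 to 20. The temperature is kept moderate so that the ylide does not attack the side-chain ketone.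

Step 13. Intermolecular acylation (oligomerisation) may outrun closure of the strained ten-membered ring, and the amine base may trigger β-elimination of the lactone oxygen from the activated acyl group. The fallback sets out from 21 and comes back at 23; it replaces base-mediated mixed-anhydride acyl transfer by an isolated, neutral thiol ester that cyclises by double activation without added base. Compound 21 is treated with 2,2'-dipyridyl disulfide and PPh3 (CH2Cl2, rt) to give the S-(pyridin-2-yl) thioester of 21 F6, which is added slowly to refluxing toluene (Corey–Nicolaou lactonisation) to give 23.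

Step 9. Facial discrimination between a vinyl and a primary alkyl substituent may be poor, so that the carbinol configuration erodes and later surfaces as a diastereomeric furopyran. The fallback sets out from 3 and comes back at 15; it sets the carbinol by transfer hydrogenation of an ynone, a substrate class that is reduced with high selectivity. Amide 3 reacts with LiC≡CSiMe3 (THF, −78 °C) to give (6R)-6-[(tert-butyldimethylsilyl)oxy]-1-(trimethylsilyl)hept-1-yn-3-one F7. Noyori transfer hydrogenation (RuCl[(S,S)-TsDPEN](p-cymene), iPrOH, rt) should give (3S,6R)-6-[(tert-butyldimethylsilyl)oxy]-1-(trimethylsilyl)hept-1-yn-3-ol F8. K2CO3 in MeOH removes the alkynyl silane to give (3S,6R)-6-[(tert-butyldimethylsilyl)oxy]hept-1-yn-3-ol F9, and semi-hydrogenation (H2, Pd/CaCO3 poisoned with Pb(OAc)2, quinoline, EtOAc) gives 15.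

Further compounds
F1 | step 11 | (3S,6R)-6-methyloxane-2,3-diol | C[C@@H]1CC[C@H](O)C(O)O1
F2 | step 11 | tert-butyl (3S,4E,9R)-9-[(tert-butyldimethylsilyl)oxy]-3-[(4-chloro-3-oxobutanoyl)oxy]-6-oxodec-4-enoate | C[C@@H](O[Si](C)(C)C(C)(C)C)CCC(=O)/C=C/[C@@H](OC(=O)CC(=O)CCl)CC(=O)OC(C)(C)C
F3 | step 11 | tert-butyl 2-[(2S,3R)-3-{(5R)-5-[(tert-butyldimethylsilyl)oxy]-2-oxohexyl}-4-(2-chloroacetyl)-5-oxooxolan-2-yl]acetate | C[C@@H](O[Si](C)(C)C(C)(C)C)CCC(=O)C[C@@H]1C(C(=O)CCl)C(=O)O[C@H]1CC(=O)OC(C)(C)C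
F4 | step 11 | acylmethyl triphenylphosphonium chloride derived from F3 | C[C@@H](O[Si](C)(C)C(C)(C)C)CCC(=O)C[C@@H]1C(C(=O)C[P+](c2ccccc2)(c2ccccc2)c2ccccc2)C(=O)O[C@H]1CC(=O)OC(C)(C)C.[Cl-]
F5 | step 11 | 4-[(triphenylphosphoranylidene)acetyl] lactone (keto-stabilised ylide) | C[C@@H](O[Si](C)(C)C(C)(C)C)CCC(=O)C[C@@H]1C(C(=O)C=P(c2ccccc2)(c2ccccc2)c2ccccc2)C(=O)O[C@H]1CC(=O)OC(C)(C)C
F6 | step 13 | S-(pyridin-2-yl) thioester of 21 | C[C@@H](O)CCC(=O)C[C@@H]1/C(=C2/C[C@@H]3O[C@H](C)CC[C@@H]3O2)C(=O)O[C@H]1CC(=O)Sc1ccccn1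
F7 | step 9 | (6R)-6-[(tert-butyldimethylsilyl)oxy]-1-(trimethylsilyl)hept-1-yn-3-one | C[C@@H](O[Si](C)(C)C(C)(C)C)CCC(=O)C#C[Si](C)(C)C
F8 | step 9 | (3S,6R)-6-[(tert-butyldimethylsilyl)oxy]-1-(trimethylsilyl)hept-1-yn-3-ol | C[C@@H](O[Si](C)(C)C(C)(C)C)CC[C@H](O)C#C[Si](C)(C)C
F9 | step 9 | (3S,6R)-6-[(tert-butyldimethylsilyl)oxy]hept-1-yn-3-ol | C[C@@H](O[Si](C)(C)C(C)(C)C)CC[C@H](O)C#C
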